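**Retrosynthetic overview**
1. Target ⇐ desilylation and alkyne hydration of a bis-anhydride that carries the 2-oxohexyl chain of ring B as a hex-1-ynyl group and the ring A alcohol as a silyl ether.
2. Ring A (hydroxymethyl anhydride) ⇐ a 3,4-disubstituted furan, oxidised with singlet oxygen and then perruthenate; the furan is bought and ring A is unveiled last.
3. Ring B ⇐ its C3=C4 bond, closed by an aldol–dehydration inside the mixed anhydride that forms when the Wolff ketene of a diazoketone captures 2-oxooct-3-ynoic acid (copy of alkylcitrate synthase/dehydratase).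
4. Enabling feature: in ring B (O1–C2(=O)–C3=C4–C5(=O)), C3 (bearing the stereogenic heptan-2-yl chain) is the α-carbon of the C2 carboxyl and C4 (bearing the 2-oxohexyl chain) is the keto carbon of an α-keto acid ending in C5, the two carboxyl carbons being bridged by O1; the alkyne makes the keto acid non-enolisable.
5. Stereocentre ⇐ Evans alkylation of an N-heptanoyl oxazolidinone with a 3-furylmethyl bromide, carried into ring B by the Wolff shift with retention. Ring order: furan (purchased) → ring B (step 9) → ring A (step 10).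

Key step: step 9

Remark on the chemistry (assumption): any 2,3-dialkylmaleic acid formed when an anhydride meets water is taken to reclose on acidification and concentration, and the target is taken to be stable as the open hydroxymethyl anhydride drawn; TBS = tert-butyl(dimethyl)silyl.

**Step 1**
Reactants: 1 furan-3,4-diyldimethanol
Product: 3 [4-({[tert-butyl(dimethyl)silyl]oxy}methyl)furan-3-yl]methanol, via sodium alkoxide 2 (not isolated)
Conditions: NaH (1.0 equiv), THF, 0 °C → rt; then TBSCl (1.0 equiv), rt
Reagents that add atoms: tert-butyldimethylsilyl chloride, CC(C)(C)[Si](C)(C)Cl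
Why: O-silylation of the sparingly soluble monosodium alkoxide of a symmetrical diol should stop at the mono-ether (statistical desymmetrisation biased by precipitation of the mono-salt).

**Step 2**
Reactants: 3 [4-({[tert-butyl(dimethyl)silyl]oxy}methyl)furan-3-yl]methanol
Product: 4 {[4-(bromomethyl)furan-3-yl]methoxy}(tert-butyl)dimethylsilane
Conditions: CBr4, PPh3, CH2Cl2, 0 °C; used at once
Reagents that add atoms: carbon tetrabromide, BrC(Br)(Br)Br
Why: The Appel reaction should convert the primary furylmethyl alcohol into the bromide under neutral conditions that spare the silyl ether and the acid-sensitive furan.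

**Step 3**
Reactants: 5 (4S)-4-benzyl-1,3-oxazolidin-2-one; 6 heptanoyl chloride
Product: 8 (4S)-4-benzyl-3-heptanoyl-1,3-oxazolidin-2-one, via lithium oxazolidinide 7 (not isolated)
Conditions: nBuLi, THF, −78 °C; then 6, −78 → 0 °C
Reagents that add atoms: none
Why: N-acylation of the lithiated Evans auxiliary with an acid chloride is the standard entry to the chiral imide.

**Step 4**
Reactants: 8 (4S)-4-benzyl-3-heptanoyl-1,3-oxazolidin-2-one; 4 {[4-(bromomethyl)furan-3-yl]methoxy}(tert-butyl)dimethylsilane
Product: 10 (4S)-4-benzyl-3-[(2R)-2-{[4-(TBSO-methyl)furan-3-yl]methyl}heptanoyl]-1,3-oxazolidin-2-one, via sodium enolate 9 (not isolated)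
Conditions: NaN(SiMe3)2, THF, −78 °C; then 4, −78 → −40 °C
Reagents that add atoms: none
Why: Evans asymmetric alkylation: the chelated (Z)-enolate should be attacked by the benzylic-type bromide on the face opposite the benzyl group of the auxiliary, which sets the (R) centre.

**Step 5**
Reactants: 10 (4S)-4-benzyl-3-[(2R)-2-{[4-(TBSO-methyl)furan-3-yl]methyl}heptanoyl]-1,3-oxazolidin-2-one
Product: 12 (2R)-2-{[4-(TBSO-methyl)furan-3-yl]methyl}heptanoic acid, via peroxy acid 11 (not isolated)
Conditions: LiOH, 30% H2O2, THF/H2O, 0 °C; then aq. Na2SO3; 1 M HCl to pH 3, cold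
Reagents that add atoms: hydrogen peroxide, OO
Why: Hydroperoxide cleavage of the Evans imide should attack the exocyclic carbonyl selectively and, after sulfite reduction of the peroxy acid, give the acid without epimerisation at 0 °C.

**Step 6**
Reactants: 12 (2R)-2-{[4-(TBSO-methyl)furan-3-yl]methyl}heptanoic acid
Product: 14 (3R)-1-diazo-3-{[4-(TBSO-methyl)furan-3-yl]methyl}octan-2-one, via mixed carbonic anhydride 13 (not isolated)
Conditions: iBuOCOCl, N-methylmorpholine, THF, −15 °C; then CH2N2, Et2O, −15 → 0 °C
Reagents that add atoms: diazomethane, C=[N+]=[N-]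
Why: Acylation of diazomethane by a mixed carbonic anhydride (first stage of the Arndt–Eistert sequence) should give the α-diazoketone without touching the α-stereocentre or the furan.

**Step 7**
Reactants: 15 hex-1-yne; 16 di-tert-butyl oxalate
Product: 19 tert-butyl 2-oxooct-3-ynoate, via hex-1-ynyllithium 17 (not isolated), via tetrahedral adduct 18 (not isolated)
Conditions: 15, nBuLi, THF, −78 °C; cannulate into 16 (2 equiv), THF, −78 °C; 1 M HCl quench at −78 °C
Reagents that add atoms: none
Why: Acylation of a lithium acetylide by a dialkyl oxalate should stop at the α-keto ester because the tetrahedral adduct persists at −78 °C until the quench.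

**Step 8**
Reactants: 19 tert-butyl 2-oxooct-3-ynoate
Product: 20 2-oxooct-3-ynoic acid
Conditions: CF3CO2H/CH2Cl2 (1:4), 0 °C → rt; toluene azeotrope; used crude
Reagents that add atoms: none
Why: Acidolysis of the tert-butyl ester (E1 loss of isobutylene) should free the acid without exposing the nucleophile-sensitive ynone to base.

**Step 9**
Reactants: 14 (3R)-1-diazo-3-{[4-(TBSO-methyl)furan-3-yl]methyl}octan-2-one; 20 2-oxooct-3-ynoic acid
Product: 25 3-[(2R)-1-[4-(TBSO-methyl)furan-3-yl]heptan-2-yl]-4-(hex-1-yn-1-yl)furan-2,5-dione, via ketene 21 (not isolated), via mixed anhydride 22 (not isolated), via aldol adduct 23 (not isolated), via mesylate 24 (not isolated)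
Conditions: 20 (1.5 equiv), Et3N (3 equiv), PhCO2Ag (10 mol %), THF, −25 °C → rt, dark; then MsCl, Et3N, 0 °C → rt
Reagents that add atoms: none
Why: Proposed new method: silver-catalysed Wolff rearrangement of 14 (1,2-shift of the stereogenic carbon with retention) should give ketene 21, the carboxylate of 20 should add to it to give mixed anhydride 22 directly as its enolate, and this enolate should close ring B by aldol addition of the former ketene carbon to the adjacent alkynyl ketone (forming the C3–C4 bond, 23), after which mesylation and E1cB elimination (24) turn that bond into the ring alkene. The closest known reaction types are the Perkin-type condensation of arylacetic acids with α-keto acids to maleic anhydrides, the capture of Wolff ketenes by oxygen nucleophiles (Arndt–Eistert) and the base-mediated closure of α-acyloxy ketones to butenolides; the bond construction is that of alkylcitrate synthase and dehydratase in maleidride biosynthesis (acyl α-carbon onto the keto group of an α-keto acid, then loss of water). Ring B closes in the 5-(enolendo)-exo-trig mode, the same formally unfavourable but routinely used mode as in the butenolide closure. No new stereocentre survives (the two ring centres of 23 are erased by the elimination), and the existing centre migrates with retention and is afterwards never α to a carbonyl group, so no epimerisation is expected. The step needs enolisation only at the ketene-derived carbon, 1,2- rather than 1,4-attack on the ynone and dehydration only into the ring: keto acid 20 has no α-hydrogen, so a single enolate and a single elimination direction exist, and 1,2-attack gives a five-membered ring where conjugate attack would need a seven-membered one. If the enolate is protonated before it cyclises, neutral 22 remains a substrate for the same closure under the Et3N of the second stage.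

**Step 10**
Reactants: 25 3-[(2R)-1-[4-(TBSO-methyl)furan-3-yl]heptan-2-yl]-4-(hex-1-yn-1-yl)furan-2,5-dione
Product: 29 3-[(2R)-1-[4-(TBSO-methyl)-2,5-dioxo-2,5-dihydrofuran-3-yl]heptan-2-yl]-4-(hex-1-yn-1-yl)furan-2,5-dione, via endoperoxide 26 (not isolated), via hydroxybutenolide 27 (not isolated), via regioisomeric hydroxybutenolide 28 (not isolated)
Conditions: O2, hν (visible), tetraphenylporphyrin (cat.), iPr2NEt, CH2Cl2, −78 °C; then (nPr4N)RuO4 (5 mol %), N-methylmorpholine N-oxide, 4 Å MS, CH2Cl2/MeCN, rt
Reagents that add atoms: dioxygen, O=O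
Why: Singlet oxygen should add [4+2] to the electron-rich furan only (the enyne anhydride is electron-poor), the amine should open endoperoxide 26 by Kornblum–DeLaMare rearrangement to the two lactols 27 and 28, and Ley–Griffith oxidation should converge both on ring A, the furan thus serving as a masked maleic anhydride.

**Step 11**
Reactants: 29 3-[(2R)-1-[4-(TBSO-methyl)-2,5-dioxo-2,5-dihydrofuran-3-yl]heptan-2-yl]-4-(hex-1-yn-1-yl)furan-2,5-dione
Product: 30 3-[(2R)-1-[4-(TBSO-methyl)-2,5-dioxo-2,5-dihydrofuran-3-yl]heptan-2-yl]-4-(2-oxohexyl)furan-2,5-dione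
Conditions: Ph3PAuNTf2 (5 mol %), H2O (5 equiv), 1,4-dioxane, 60 °C; concentrate from toluene
Reagents that add atoms: water, O
Why: Gold-catalysed alkyne hydration (Kucherov-type) should place oxygen on the alkyne carbon remote from ring B, because the ring polarises the alkyne as a vinylogous ynone and its adjacent carbonyl can assist attack at that carbon, so that the 2-oxohexyl ketone results.

**Step 12**
Reactants: 30 3-[(2R)-1-[4-(TBSO-methyl)-2,5-dioxo-2,5-dihydrofuran-3-yl]heptan-2-yl]-4-(2-oxohexyl)furan-2,5-dione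
Product: 31 3-[(2R)-1-[4-(hydroxymethyl)-2,5-dioxo-2,5-dihydrofuran-3-yl]heptan-2-yl]-4-(2-oxohexyl)furan-2,5-dione (CNP0537712.2)
Conditions: 48% aq. HF, MeCN, 0 °C → rt; concentrate from toluene
Reagents that add atoms: none
Why: Acidic fluoride desilylation should free the primary alcohol without base, so that the anhydrides, the acidic methylene next to the ketone and the allylic stereocentre are not disturbed.

**Compound list**
1 | furan-3,4-diyldimethanol | OCc1cocc1CO | starting material
2 | sodium [4-(hydroxymethyl)furan-3-yl]methanolate | [Na+].[O-]Cc1cocc1CO | intermediate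
3 | [4-({[tert-butyl(dimethyl)silyl]oxy}methyl)furan-3-yl]methanol | OCc1cocc1CO[Si](C)(C)C(C)(C)C | intermediate
4 | {[4-(bromomethyl)furan-3-yl]methoxy}(tert-butyl)dimethylsilane | BrCc1cocc1CO[Si](C)(C)C(C)(C)C | intermediate
5 | (4S)-4-benzyl-1,3-oxazolidin-2-one | O=C1N[C@@H](Cc2ccccc2)CO1 | starting material
6 | heptanoyl chloride | CCCCCCC(Cl)=O | starting material
7 | lithium salt (N-lithio) of (4S)-4-benzyl-1,3-oxazolidin-2-one | [Li+].O=C1[N-][C@@H](Cc2ccccc2)CO1 | intermediate
8 | (4S)-4-benzyl-3-heptanoyl-1,3-oxazolidin-2-one | CCCCCCC(=O)N1[C@@H](Cc2ccccc2)COC1=O | intermediate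
9 | sodium (Z)-enolate of 8 | [Na+].CCCCC/C=C(\[O-])N1[C@@H](Cc2ccccc2)COC1=O | intermediate
10 | (4S)-4-benzyl-3-[(2R)-2-{[4-({[tert-butyl(dimethyl)silyl]oxy}methyl)furan-3-yl]methyl}heptanoyl]-1,3-oxazolidin-2-one | CCCCC[C@H](Cc1cocc1CO[Si](C)(C)C(C)(C)C)C(=O)N1[C@@H](Cc2ccccc2)COC1=O | intermediate
11 | (2R)-2-{[4-({[tert-butyl(dimethyl)silyl]oxy}methyl)furan-3-yl]methyl}heptaneperoxoic acid (present as its lithium salt) | CCCCC[C@H](Cc1cocc1CO[Si](C)(C)C(C)(C)C)C(=O)OO | intermediate
12 | (2R)-2-{[4-({[tert-butyl(dimethyl)silyl]oxy}methyl)furan-3-yl]methyl}heptanoic acid | CCCCC[C@H](Cc1cocc1CO[Si](C)(C)C(C)(C)C)C(O)=O | intermediate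
13 | mixed anhydride of 12 with isobutyl hydrogen carbonate | CCCCC[C@H](Cc1cocc1CO[Si](C)(C)C(C)(C)C)C(=O)OC(=O)OCC(C)C | intermediate
14 | (3R)-1-diazo-3-{[4-({[tert-butyl(dimethyl)silyl]oxy}methyl)furan-3-yl]methyl}octan-2-one | CCCCC[C@H](Cc1cocc1CO[Si](C)(C)C(C)(C)C)C(=O)C=[N+]=[N-] | intermediate
15 | hex-1-yne | CCCCC#C | starting material
16 | di-tert-butyl oxalate | CC(C)(C)OC(=O)C(=O)OC(C)(C)C | starting material
17 | hex-1-yn-1-yllithium | [Li]C#CCCCC | intermediate
18 | lithium alkoxide of tert-butyl 2-tert-butoxy-2-hydroxyoct-3-ynoate (tetrahedral adduct) | [Li]OC(C#CCCCC)(OC(C)(C)C)C(=O)OC(C)(C)C | intermediate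
19 | tert-butyl 2-oxooct-3-ynoate | CCCCC#CC(=O)C(=O)OC(C)(C)C | intermediate
20 | 2-oxooct-3-ynoic acid | CCCCC#CC(=O)C(O)=O | intermediate
21 | (3R)-3-{[4-({[tert-butyl(dimethyl)silyl]oxy}methyl)furan-3-yl]methyl}oct-1-en-1-one (ketene) | CCCCC[C@H](Cc1cocc1CO[Si](C)(C)C(C)(C)C)C=C=O | intermediate
22 | (3R)-3-{[4-({[tert-butyl(dimethyl)silyl]oxy}methyl)furan-3-yl]methyl}octanoic 2-oxooct-3-ynoic anhydride (formed as its enolate) | CCCCC[C@H](Cc1cocc1CO[Si](C)(C)C(C)(C)C)CC(=O)OC(=O)C(=O)C#CCCCC | intermediate
23 | 3-(hex-1-yn-1-yl)-3-hydroxy-4-[(2R)-1-[4-({[tert-butyl(dimethyl)silyl]oxy}methyl)furan-3-yl]heptan-2-yl]oxolane-2,5-dione (mixture at the two ring centres) | CCCCC[C@H](Cc1cocc1CO[Si](C)(C)C(C)(C)C)C1C(=O)OC(=O)C1(O)C#CCCCC | intermediate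
24 | methanesulfonate of 23 at the tertiary hydroxyl | CCCCC[C@H](Cc1cocc1CO[Si](C)(C)C(C)(C)C)C1C(=O)OC(=O)C1(OS(C)(=O)=O)C#CCCCC | intermediate
25 | 3-[(2R)-1-[4-({[tert-butyl(dimethyl)silyl]oxy}methyl)furan-3-yl]heptan-2-yl]-4-(hex-1-yn-1-yl)furan-2,5-dione | CCCCC[C@H](Cc1cocc1CO[Si](C)(C)C(C)(C)C)C1=C(C#CCCCC)C(=O)OC1=O | intermediate
26 | furan 2,5-endoperoxide of 25 (2,3,7-trioxabicyclo[2.2.1]hept-5-ene; bridgeheads unassigned) | CCCCC[C@H](CC1=C(CO[Si](C)(C)C(C)(C)C)C2OOC1O2)C1=C(C#CCCCC)C(=O)OC1=O | intermediate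
27 | 5-hydroxybutenolide with the lactone carbonyl next to the silyloxymethyl-bearing carbon (lactol centre unassigned) | CCCCC[C@H](CC1=C(CO[Si](C)(C)C(C)(C)C)C(=O)OC1O)C1=C(C#CCCCC)C(=O)OC1=O | intermediate
28 | 5-hydroxybutenolide with the lactone carbonyl next to the chain-bearing carbon (lactol centre unassigned) | CCCCC[C@H](CC1=C(CO[Si](C)(C)C(C)(C)C)C(O)OC1=O)C1=C(C#CCCCC)C(=O)OC1=O | intermediate
29 | 3-[(2R)-1-[4-({[tert-butyl(dimethyl)silyl]oxy}methyl)-2,5-dioxo-2,5-dihydrofuran-3-yl]heptan-2-yl]-4-(hex-1-yn-1-yl)furan-2,5-dione | CCCCC[C@H](CC1=C(CO[Si](C)(C)C(C)(C)C)C(=O)OC1=O)C1=C(C#CCCCC)C(=O)OC1=O | intermediate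
30 | 3-[(2R)-1-[4-({[tert-butyl(dimethyl)silyl]oxy}methyl)-2,5-dioxo-2,5-dihydrofuran-3-yl]heptan-2-yl]-4-(2-oxohexyl)furan-2,5-dione | CCCCC[C@H](CC1=C(CO[Si](C)(C)C(C)(C)C)C(=O)OC1=O)C1=C(CC(=O)CCCC)C(=O)OC1=O | intermediate
31 | 3-[(2R)-1-[4-(hydroxymethyl)-2,5-dioxo-2,5-dihydrofuran-3-yl]heptan-2-yl]-4-(2-oxohexyl)furan-2,5-dione (CNP0537712.2) | CCCCC[C@H](CC1=C(CO)C(=O)OC1=O)C1=C(CC(=O)CCCC)C(=O)OC1=O | target

**Totals**
Total step count: 12. Longest linear sequence: 9 steps (1, 2, 4, 5, 6, 9, 10, 11, 12).

**Steps most likely to fail**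

Step 9 (Proposed new method). What may go wrong:
- The anhydride enolate may be protonated and the anhydrides may scramble before the aldol closure takes place.
- The carboxylate or the amine may add in conjugate fashion to the ynone.
- The silver carbenoid may be trapped by the tethered furan instead of undergoing the 1,2-shift.

Fallback by known chemistry, setting out from 14: Wolff rearrangement in tert-butanol (PhCO2Ag, Et3N, tBuOH/THF; Arndt–Eistert homologation through ketene 21) should give tert-butyl (3R)-3-{[4-(TBSO-methyl)furan-3-yl]methyl}octanoate F1. LiN(iPr)2 in THF at −78 °C should convert it into its lithium enolate F2. Intermolecular aldol addition of F2 to keto ester 19 should give the di-tert-butyl 2-hydroxysuccinate F3 as a diastereomer mixture. ZnBr2 in CH2Cl2 should cleave both tert-butyl esters to the hydroxy diacid F4. MsCl/Et3N should then close the anhydride, so that the fallback comes back to the route at 23, which the same reagent carries through 24 to 25.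

Step 11. What may go wrong:
- Activation of the electron-poor alkyne may be sluggish.
- Water may attack the alkyne carbon next to the ring.
- The anhydrides may open irreversibly in the warm aqueous medium.

Fallback, setting out from 29: conjugate hydroiodination (NaI, AcOH, 60 °C; iodide adds at the alkyne carbon remote from the ring, anti-addition) should give the (Z)-2-iodohex-1-enyl bis-anhydride F5. Its vinylogous β-iodo enone unit should be hydrolysed by addition–elimination (aq. HCl, THF, 50 °C), and the fallback comes back to the route at 30.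

Step 10. What may go wrong:
- The endoperoxide may decompose before the base-induced rearrangement.
- The amine may attack the alkynyl anhydride.
- Oxidation of the lactols may stop short of the anhydride.

Fallback, setting out from 25: bromonium-induced oxidative opening of the furan (NBS, NaHCO3, acetone/H2O, −20 °C) should give the (Z)-enedial F6. Pinnick oxidation (NaClO2, NaH2PO4, 2-methyl-2-butene, tBuOH/H2O) should give the maleic diacid F7, which should lose water on acidic work-up and concentration, so that the fallback comes back to the route at 29.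

**Further compounds**
F1 | step 9 | tert-butyl (3R)-3-{[4-({[tert-butyl(dimethyl)silyl]oxy}methyl)furan-3-yl]methyl}octanoate | CCCCC[C@H](Cc1cocc1CO[Si](C)(C)C(C)(C)C)CC(=O)OC(C)(C)C
F2 | step 9 | lithium enolate of F1 (geometry unassigned) | [Li+].CCCCC[C@H](Cc1cocc1CO[Si](C)(C)C(C)(C)C)C=C([O-])OC(C)(C)C
F3 | step 9 | di-tert-butyl 2-(hex-1-yn-1-yl)-2-hydroxy-3-[(2R)-1-[4-({[tert-butyl(dimethyl)silyl]oxy}methyl)furan-3-yl]heptan-2-yl]butanedioate | CCCCC[C@H](Cc1cocc1CO[Si](C)(C)C(C)(C)C)C(C(=O)OC(C)(C)C)C(O)(C#CCCCC)C(=O)OC(C)(C)C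
F4 | step 9 | 2-(hex-1-yn-1-yl)-2-hydroxy-3-[(2R)-1-[4-({[tert-butyl(dimethyl)silyl]oxy}methyl)furan-3-yl]heptan-2-yl]butanedioic acid | CCCCC[C@H](Cc1cocc1CO[Si](C)(C)C(C)(C)C)C(C(O)=O)C(O)(C#CCCCC)C(O)=O
F5 | step 11 | 3-[(2R)-1-[4-({[tert-butyl(dimethyl)silyl]oxy}methyl)-2,5-dioxo-2,5-dihydrofuran-3-yl]heptan-2-yl]-4-[(Z)-2-iodohex-1-en-1-yl]furan-2,5-dione | CCCCC[C@H](CC1=C(CO[Si](C)(C)C(C)(C)C)C(=O)OC1=O)C1=C(/C=C(\I)CCCC)C(=O)OC1=O
F6 | step 10 | (Z)-enedial from opening of the furan of 25: 3-[(2R)-1-[(2Z)-2,3-diformyl-4-{[tert-butyl(dimethyl)silyl]oxy}but-2-en-1-yl] chain as heptan-2-yl substituent]-4-(hex-1-yn-1-yl)furan-2,5-dione | CCCCC[C@H](C/C(C=O)=C(/C=O)CO[Si](C)(C)C(C)(C)C)C1=C(C#CCCCC)C(=O)OC1=O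
F7 | step 10 | (Z)-maleic diacid corresponding to F6 (both formyl groups oxidised to carboxyl) | CCCCC[C@H](C/C(C(O)=O)=C(/C(O)=O)CO[Si](C)(C)C(C)(C)C)C1=C(C#CCCCC)C(=O)OC1=O
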